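A small charge of solid D, 0.066 M, is still 6.00 times its solubility, and we want to know what the flask holds after 12 h under G with catalyst L.

D 0.066 M; G 12 mM (held); L 3.3 mM; time 12 h

    G ⇌ Z, rate k1*(csat - [Z]) (k1 = 3.3 × 10⁻⁴ s⁻¹, csat = 12 mM)
    X + Z + L → L + E (k2 = 1.4 L² mol⁻² s⁻¹)
    D ⇌ X, rate k3*(cs3 - [X]) while solid is left; crystals form when [X] > cs3 (cs3 = 11 mM, k3 = 6.3 × 10⁻⁵ s⁻¹)
    X ⇌ J (K4 = 1.9, k4 = 2.0 × 10⁻⁵ s⁻¹)
    X + L → X.L (k5 = 7.6 × 10⁻⁴ L mol⁻¹ s⁻¹)

- solid, in amounts per volume of the solution: D
- at the start none of Z is dissolved
- at the start none of D is in solution
- run time (flask): 12 h

- the E standing at 12 h, as a percentage of the D charged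
- concentration of Z in solution at 6.0 h, in percent of saturation
- the change that raises the amount of E at 12 h, in percent of the D charged most ("none" if none brings more than 2 percentage points) (cedar / alder / elm / ash / none)
- amount of E at 12 h, in percent of the D charged, after alder

- cedar: doubling the amount of L, all else as stated
- alder: doubling the solubility in step 3, all else as stated
- elm: doubling the transfer coefficient of step 1, all else as stated
- ash: doubling the saturation concentration of G, all else as stated

Dissolution can deliver 45.4% of the charge by then even into a solution kept empty, less than the charge, so we expect solid to lie in the flask for the whole run. The bench rule says that while solid lies there, cX stands at the solubility. The gas crosses over in about 0.842 h, shorter than the run, so we put cZ at saturation, and for this first reckoning we also hold cL at its charge. The reaction to E then becomes a pseudo-first-order loss of X with constant kr, 5.54 × 10⁻⁵ s⁻¹. Applied honestly, the rule gives 39.9% of D as E.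

But the rule needs kr far below the dissolution coefficient, and the ratio of the two is 0.880. So we do not expect cX to stay at the solubility, and we let it settle where feed meets drains. We call the share it keeps the holding fraction: the dissolution coefficient divided by the sum of itself, kr, the forward constant to J and the constant of loss to X.L at charged cL, 44.7%. That puts cX at 4.92 mM, approached with a time constant of about 1.97 h. Making E at kr times this level after a lag of that length gives 14.9% of D, with cZ still put at saturation and cL still held at its charge. Against this draw, we reckon cZ at 93.6% of saturation.

In this reckoning, doubling the solubility doubles the rate, giving 29.8%. Doubling the saturation concentration also lowers the holding fraction, so the rate rises by a factor of 1.44, and doubling L by 1.42. Doubling the transfer coefficient lifts our reckoned cZ to 96.7% of saturation. We choose alder.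

The forecast gives 13.3% of D as E, lower than our figure, cZ at 93.5% of saturation at 6.0 h, alder as the best change and 24% after it, holding that “Doubling the solubility nearly doubles X and hence the rate”.

The simulation gives 13.6% of D as E, cZ at 94.0% of saturation at 6.0 h, alder as the best change with a gain of 11 percentage points, and 24.8% after it, less than our doubled figure.

At 12.0 h this flask makes X 1.05 times as fast as it uses X up, the near balance that the holding fraction supposes, and X stands at 5.45 mM, which is 49.6% of the solubility against our 44.7%. The holding fraction contains no charge of D, and the neighbour flask with 0.040 M of D holds X at 13.6% of its own charge at 12.0 h, which is 5.44 mM, or 49.6% of the solubility.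

The numbers of this flask were chosen freely; no experiment stands behind them.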